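The indane is cut at C1–C2 and C3–C3a: rings A and B are first joined through C1 as a diaryl carbinol, and C2–C3 with the isopropylidene group comes from 3-methylbuta-1,2-diene. Two features are used: a cation at C1, flanked by both arenes, is stabilised by the dioxane oxygen of ring B ortho to the point of attachment, and C3a of ring A is activated from the para position by the oxygen on C6. In one operation a chiral Brønsted acid ionises the carbinol, the allene is added and the cyclopentane closes, which also sets C1. The precursor carries ring A as a bis-TIPS ether and the tertiary alcohol as a TES ether.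

Key step: step 8

Remarks
- Numbering: indane C1 (diarylmethine), C2 (isopropylidene carbon), C3 (CH2), C3a–C7a (ring A); ring B is the arene of the 1,4-benzodioxane. The target is (1S) at the indane and (S) at the dioxane carbon.
- Abbreviations: ArA = 3-(triisopropylsilyloxy)-2-[(triisopropylsilyloxy)methyl]phenyl; ArB = (3S)-7-methyl-3-[2-(triethylsilyloxy)propan-2-yl]-2,3-dihydro-1,4-benzodioxin-5-yl.
- Assumption: 2-bromo-6-hydroxybenzaldehyde is purchased, which fixes the 1,2,3-pattern of ring A from the start.
- Assumption: the sense of induction of the chiral acid in step 8 cannot be predicted; both antipodes are accessible and the one that gives (1S) is to be identified in a first test. The C1 epimer and any material from the minor enantiomer of 6 are diastereomers of 17 and should be separable.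
- Design of the precursor: both ring A oxygens carry the bulky TIPS group so that the benzylic oxygen neither migrates its silyl group to the aryllithium (step 7) nor traps the cation (step 8); the free carbinol hydroxyl is the leaving group and the water formed is taken up by sieves.

Step 1
Reactants: 1 2-bromo-6-hydroxybenzaldehyde
Product: 2 3-bromo-2-(hydroxymethyl)phenol
Conditions: NaBH4, MeOH, 0 °C; aq. NH4Cl
Reagents that add atoms: none
Why: Borohydride reduction of the aryl aldehyde (carbonyl reduction) should leave the aryl bromide and the phenol untouched.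

Step 2
Reactants: 2 3-bromo-2-(hydroxymethyl)phenol
Product: 3 {[2-bromo-6-(triisopropylsilyloxy)phenyl]methoxy}triisopropylsilane
Conditions: TIPSOTf (2.4 equiv), 2,6-lutidine, CH2Cl2, 0 °C to rt
Reagents that add atoms: triisopropylsilyl trifluoromethanesulfonate, CC(C)[Si](C(C)C)(C(C)C)OS(=O)(=O)C(F)(F)F
Why: A silyl triflate with a hindered pyridine base should silylate both the phenol and the flanked primary benzylic alcohol (silyl ether formation).

Step 3
Reactants: 4 3-methylbut-2-en-1-ol
Product: 6 [(2R)-3,3-dimethyloxiran-2-yl]methyl 4-methylbenzenesulfonate, via epoxy alcohol 5 (not isolated)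
Conditions: Ti(OiPr)4 (5 mol %), D-(−)-diisopropyl tartrate (6 mol %), t-BuOOH, 4 Å sieves, CH2Cl2, −20 °C; then P(OMe)3; then Et3N, DMAP (cat.), TsCl, −10 to 0 °C
Reagents that add atoms: tert-butyl hydroperoxide, CC(C)(C)OO; 4-methylbenzenesulfonyl chloride, Cc1ccc(cc1)S(Cl)(=O)=O
Why: Sharpless asymmetric epoxidation with the D-(−)-tartrate should deliver oxygen to the face that gives the (2R)-epoxy alcohol 5, and sulfonylation in the same flask avoids isolating this small water-soluble alcohol.

Step 4
Reactants: 7 3-bromo-2-hydroxy-5-methylbenzaldehyde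
Product: 8 2,3-dihydroxy-5-methylbenzaldehyde
Conditions: Cu powder (cat.), aq. NaOH, reflux, N2; then HCl
Reagents that add atoms: sodium hydroxide, [Na+].[OH-]
Why: Ullmann-type hydroxylation should replace the bromide ortho to the phenoxide by hydroxide, the phenoxide form shielding the aldehyde from Cannizzaro chemistry.

Step 5
Reactants: 8 2,3-dihydroxy-5-methylbenzaldehyde; 6 [(2R)-3,3-dimethyloxiran-2-yl]methyl 4-methylbenzenesulfonate
Product: 10 (3S)-3-(2-hydroxypropan-2-yl)-7-methyl-2,3-dihydro-1,4-benzodioxine-5-carbaldehyde, via sodium phenoxide 9 (not isolated)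
Conditions: NaH (2.1 equiv), DMSO, rt; then 6 (1.0 equiv), rt; then 60 °C; aq. NH4Cl
Reagents that add atoms: none
Why: In the dianion the 3-oxide, which is not conjugated to the formyl group, should be the more nucleophilic and displace the tosylate at CH2 (Williamson etherification), after which the 2-phenoxide opens the epoxide at its secondary carbon (6-exo-tet) with inversion, turning (2R) of 6 into the (S) dioxane centre.

Step 6
Reactants: 10 (3S)-3-(2-hydroxypropan-2-yl)-7-methyl-2,3-dihydro-1,4-benzodioxine-5-carbaldehyde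
Product: 11 (3S)-7-methyl-3-[2-(triethylsilyloxy)propan-2-yl]-2,3-dihydro-1,4-benzodioxine-5-carbaldehyde
Conditions: TESOTf, 2,6-lutidine, CH2Cl2, −78 to 0 °C
Reagents that add atoms: triethylsilyl trifluoromethanesulfonate, CC[Si](CC)(CC)OS(=O)(=O)C(F)(F)F
Why: Silyl triflate caps the hindered tertiary alcohol (silyl ether formation) so that it neither quenches the aryllithium nor traps cations later, and the non-enolisable aldehyde is inert.

Step 7
Reactants: 3 {[2-bromo-6-(triisopropylsilyloxy)phenyl]methoxy}triisopropylsilane; 11 (3S)-7-methyl-3-[2-(triethylsilyloxy)propan-2-yl]-2,3-dihydro-1,4-benzodioxine-5-carbaldehyde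
Product: 13 diaryl carbinol ArA–CH(OH)–ArB (both epimers at the carbinol carbon), via aryllithium 12 (not isolated)
Conditions: n-BuLi, THF, −78 °C; then 11, −78 to −40 °C; aq. NH4Cl
Reagents that add atoms: none
Why: Bromine–lithium exchange followed by 1,2-addition of the aryllithium to the aldehyde should join the rings, and both epimers are usable because the carbinol centre is ionised in step 8.

Step 8
Reactants: 13 diaryl carbinol ArA–CH(OH)–ArB; 14 3-methylbuta-1,2-diene
Product: 17 (1S)-1-ArB-2-(propan-2-ylidene)-6-(triisopropylsilyloxy)-7-[(triisopropylsilyloxy)methyl]indane, via diarylmethyl cation 15 (not isolated), via allyl cation 16 (not isolated)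
Conditions: chiral imidodiphosphorimidate Brønsted acid [two 3,3'-bis(3,5-bis(trifluoromethyl)phenyl)-BINOL units, N-triflyl groups] (5 mol %), 14 (5 equiv), 5 Å sieves, toluene, −40 °C; Et3N quench
Reagents that add atoms: none
Why: Proposed new method: the acid protonates the carbinol of 13 and water leaves to the sieves, giving cation 15, which is stabilised by the lone pair of the dioxane oxygen ortho to it and is paired with the confined chiral anion; 15 attacks the central carbon of allene 14 (C1–C2), the tertiary cation so formed turns through 90 degrees into the 1,1-dimethylallyl cation 16, and C3a of ring A attacks its CH2 terminus (C3–C3a) before the proton returns to the anion. The closest known chemistry is the acid-catalysed formal [3+2] annulation of benzhydryl cations with alkenes to 1-arylindanes, together with central-carbon attack of carbocations on 1,1-dialkylallenes and ion-pair control of benzylic cations by chiral phosphate-type anions. The cyclopentane ring is closed by an intramolecular Friedel–Crafts allylic alkylation in which C3a adds to the primary allyl terminus from outside the allyl plane, so that C2=CMe2 remains exocyclic. The C1 stereocentre is set in the first C–C bond formation by the chiral anion, which shields one face of planar 15 (the dioxane centre is too remote to help), and the ring closure does not touch it. Central attack on 14 is secured by the gem-dimethyl group, since only this mode leads to a tertiary and then allylic cation; closure at C3a is secured by the para silyloxy group on C6 with C7 blocked; closure at CH2 and not at CMe2 is favoured by the lower steric demand and the more stable tetrasubstituted alkene, but is unproven. The bulky TIPS group keeps the benzylic oxygen from trapping 15 as a phthalan, and low temperature with a catalytic, confined acid should spare the skipped alkene.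

Step 9
Reactants: 17 (1S)-1-ArB-2-(propan-2-ylidene)-6-(triisopropylsilyloxy)-7-[(triisopropylsilyloxy)methyl]indane
Product: 18 (1S)-7-(hydroxymethyl)-1-[(3S)-3-(2-hydroxypropan-2-yl)-7-methyl-2,3-dihydro-1,4-benzodioxin-5-yl]-2-(propan-2-ylidene)indan-6-ol
Conditions: TBAF, AcOH, THF, 0 °C to rt
Reagents that add atoms: none
Why: Fluoride cleaves all three Si–O bonds (desilylation), and the acetic acid buffer keeps the medium from becoming basic enough to move the skipped alkene.

Step 10
Reactants: 18 (1S)-7-(hydroxymethyl)-1-[(3S)-3-(2-hydroxypropan-2-yl)-7-methyl-2,3-dihydro-1,4-benzodioxin-5-yl]-2-(propan-2-ylidene)indan-6-ol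
Product: 19 Diaporindene H
Conditions: MnO2, CH2Cl2, rt
Reagents that add atoms: none
Why: MnO2 oxidises benzylic alcohols selectively (heterogeneous benzylic oxidation), so the tertiary alcohol, the phenol and the tetrasubstituted alkene should stay unchanged.

Compound list
1 | 2-bromo-6-hydroxybenzaldehyde | O=Cc1c(O)cccc1Br | starting material
2 | 3-bromo-2-(hydroxymethyl)phenol | OCc1c(O)cccc1Br | intermediate
3 | {[2-bromo-6-(triisopropylsilyloxy)phenyl]methoxy}triisopropylsilane (ring A bromide) | Brc1cccc(O[Si](C(C)C)(C(C)C)C(C)C)c1CO[Si](C(C)C)(C(C)C)C(C)C | intermediate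
4 | 3-methylbut-2-en-1-ol | CC(C)=CCO | starting material
5 | [(2R)-3,3-dimethyloxiran-2-yl]methanol | CC1(C)O[C@@H]1CO | intermediate (not isolated)
6 | [(2R)-3,3-dimethyloxiran-2-yl]methyl 4-methylbenzenesulfonate | CC1(C)O[C@@H]1COS(=O)(=O)c1ccc(C)cc1 | intermediate
7 | 3-bromo-2-hydroxy-5-methylbenzaldehyde | Cc1cc(Br)c(O)c(C=O)c1 | starting material
8 | 2,3-dihydroxy-5-methylbenzaldehyde | Cc1cc(O)c(O)c(C=O)c1 | intermediate
9 | sodium 2-{[(2R)-3,3-dimethyloxiran-2-yl]methoxy}-6-formyl-4-methylphenolate | CC1(C)O[C@@H]1COc1cc(C)cc(C=O)c1[O-].[Na+] | intermediate (not isolated)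
10 | (3S)-3-(2-hydroxypropan-2-yl)-7-methyl-2,3-dihydro-1,4-benzodioxine-5-carbaldehyde (formyl group ortho to the ring oxygen that carries the stereocentre) | O=Cc1cc(C)cc2c1O[C@H](C(C)(C)O)CO2 | intermediate
11 | (3S)-7-methyl-3-[2-(triethylsilyloxy)propan-2-yl]-2,3-dihydro-1,4-benzodioxine-5-carbaldehyde | O=Cc1cc(C)cc2c1O[C@H](C(C)(C)O[Si](CC)(CC)CC)CO2 | intermediate
12 | {3-(triisopropylsilyloxy)-2-[(triisopropylsilyloxy)methyl]phenyl}lithium | [Li]c1cccc(O[Si](C(C)C)(C(C)C)C(C)C)c1CO[Si](C(C)C)(C(C)C)C(C)C | intermediate (not isolated)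
13 | ArA–CH(OH)–ArB, diaryl carbinol, both carbinol epimers, dioxane centre (S) | OC(c1cccc(O[Si](C(C)C)(C(C)C)C(C)C)c1CO[Si](C(C)C)(C(C)C)C(C)C)c1cc(C)cc2c1O[C@H](C(C)(C)O[Si](CC)(CC)CC)CO2 | intermediate
14 | 3-methylbuta-1,2-diene | CC(C)=C=C | starting material
15 | ArA–CH(+)–ArB, diarylmethyl cation paired with the catalyst anion | [CH+](c1cccc(O[Si](C(C)C)(C(C)C)C(C)C)c1CO[Si](C(C)C)(C(C)C)C(C)C)c1cc(C)cc2c1O[C@H](C(C)(C)O[Si](CC)(CC)CC)CO2 | intermediate (not isolated)
16 | 1,1-dimethylallyl cation carrying the (S)-ArA(ArB)CH group on its central carbon | CC(C)=C([CH2+])[C@@H](c1cccc(O[Si](C(C)C)(C(C)C)C(C)C)c1CO[Si](C(C)C)(C(C)C)C(C)C)c1cc(C)cc2c1O[C@H](C(C)(C)O[Si](CC)(CC)CC)CO2 | intermediate (not isolated)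
17 | (1S)-1-ArB-2-(propan-2-ylidene)-6-(triisopropylsilyloxy)-7-[(triisopropylsilyloxy)methyl]indane | CC(C)=C1Cc2ccc(O[Si](C(C)C)(C(C)C)C(C)C)c(CO[Si](C(C)C)(C(C)C)C(C)C)c2[C@H]1c1cc(C)cc2c1O[C@H](C(C)(C)O[Si](CC)(CC)CC)CO2 | intermediate
18 | (1S)-7-(hydroxymethyl)-1-[(3S)-3-(2-hydroxypropan-2-yl)-7-methyl-2,3-dihydro-1,4-benzodioxin-5-yl]-2-(propan-2-ylidene)indan-6-ol | CC(C)=C1Cc2ccc(O)c(CO)c2[C@H]1c1cc(C)cc2c1O[C@H](C(C)(C)O)CO2 | intermediate
19 | Diaporindene H: the 7-carbaldehyde of 18, (1S) at the indane and (S) at the dioxane carbon | CC(C)=C1Cc2ccc(O)c(C=O)c2[C@H]1c1cc(C)cc2c1O[C@H](C(C)(C)O)CO2 | target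

Total step count: 10. Longest linear sequence: 7 steps (from 7 or from 4 to 19).

Steps most likely to fail

1. Step 8 (proposed new method). The chiral anion may discriminate the two faces of cation 15 poorly, 15 may add to the CH2 end of the allene, the allene may oligomerise, the benzylic oxygen may capture 15, or 16 may close through its tertiary end. The fallback uses known reactions only, sets out from 3 and 11 and comes back at 17. Bromine–lithium exchange on 3 and quenching with B(OiPr)3 should give ring A boronic acid F1. A Horner–Wadsworth–Emmons reaction of 11 with trimethyl phosphonoacetate (NaH, THF) should give ring B cinnamate F2. Hayashi–Miyaura conjugate arylation of F2 with F1 (Rh(acac)(C2H4)2, the BINAP antipode that leads to 3S, aqueous dioxane) should give diarylpropanoate F3 and so fix C1 by a well-mapped catalyst. The ester enolate (LiN(iPr)2, THF, −78 °C) is aminomethylated with Eschenmoser's salt to Mannich base F4, which on quaternisation with MeI and elimination should give α-methylene ester F5. MeLi with CeCl3 should add twice to give tertiary allylic alcohol F6. A catalytic achiral acid (diphenyl phosphate, CH2Cl2, 0 °C) then ionises F6 to allyl cation 16 without touching C1, and an intramolecular Friedel–Crafts allylic alkylation returns to 17. This closure still passes through 16, but as a separate step it can be optimised on its own.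

2. Step 5. Alkylation may take place on the wrong phenoxide oxygen, or the formyl-conjugated phenoxide may open the epoxide too slowly, so that the epoxide is lost. The fallback enforces the order by protection, sets out from 7 (with 6) and comes back at 10. Phenol 7 is converted with PMBCl and K2CO3 into 4-methoxybenzyl ether F7. Miyaura borylation (B2pin2, Pd(dppf)Cl2, KOAc) should give boronate F8, and oxidation with NaBO3 should give phenol F9, in which only the oxygen meant for the CH2 group is free. Alkylation with 6 (K2CO3, DMF) should give epoxy ether F10. DDQ removes the PMB group to free phenol F11, which K2CO3 in warm DMF should cyclise to 10.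

3. Step 10. The electron-rich free phenol may be oxidised (quinone methide formation or oxidative coupling) in competition with the benzylic alcohol. The fallback oxidises with the phenol still masked, sets out from 17 and comes back at 19. HF·pyridine in THF/pyridine should remove the TES group and the alkyl TIPS ether but leave the more acid-stable aryl TIPS ether, giving diol F12. Dess–Martin periodinane (NaHCO3, CH2Cl2) should give silyl-protected aldehyde F13, and TBAF/AcOH then frees the phenol to give 19.

Further compounds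
F1 | step 8 | {3-(triisopropylsilyloxy)-2-[(triisopropylsilyloxy)methyl]phenyl}boronic acid | OB(O)c1cccc(O[Si](C(C)C)(C(C)C)C(C)C)c1CO[Si](C(C)C)(C(C)C)C(C)C
F2 | step 8 | methyl (E)-3-ArB-prop-2-enoate | COC(=O)/C=C/c1cc(C)cc2c1O[C@H](C(C)(C)O[Si](CC)(CC)CC)CO2
F3 | step 8 | methyl (3S)-3-ArA-3-ArB-propanoate | COC(=O)C[C@@H](c1cccc(O[Si](C(C)C)(C(C)C)C(C)C)c1CO[Si](C(C)C)(C(C)C)C(C)C)c1cc(C)cc2c1O[C@H](C(C)(C)O[Si](CC)(CC)CC)CO2
F4 | step 8 | methyl (3S)-2-[(dimethylamino)methyl]-3-ArA-3-ArB-propanoate, both C2 epimers | COC(=O)C(CN(C)C)[C@@H](c1cccc(O[Si](C(C)C)(C(C)C)C(C)C)c1CO[Si](C(C)C)(C(C)C)C(C)C)c1cc(C)cc2c1O[C@H](C(C)(C)O[Si](CC)(CC)CC)CO2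
F5 | step 8 | methyl 2-[(S)-ArA(ArB)methyl]prop-2-enoate | COC(=O)C(=C)[C@@H](c1cccc(O[Si](C(C)C)(C(C)C)C(C)C)c1CO[Si](C(C)C)(C(C)C)C(C)C)c1cc(C)cc2c1O[C@H](C(C)(C)O[Si](CC)(CC)CC)CO2
F6 | step 8 | 2-methyl-3-[(R)-ArA(ArB)methyl]but-3-en-2-ol | CC(C)(O)C(=C)[C@@H](c1cccc(O[Si](C(C)C)(C(C)C)C(C)C)c1CO[Si](C(C)C)(C(C)C)C(C)C)c1cc(C)cc2c1O[C@H](C(C)(C)O[Si](CC)(CC)CC)CO2
F7 | step 5 | 3-bromo-2-[(4-methoxyphenyl)methoxy]-5-methylbenzaldehyde | COc1ccc(COc2c(Br)cc(C)cc2C=O)cc1
F8 | step 5 | 2-[(4-methoxyphenyl)methoxy]-5-methyl-3-(4,4,5,5-tetramethyl-1,3,2-dioxaborolan-2-yl)benzaldehyde | COc1ccc(COc2c(B3OC(C)(C)C(C)(C)O3)cc(C)cc2C=O)cc1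
F9 | step 5 | 3-hydroxy-2-[(4-methoxyphenyl)methoxy]-5-methylbenzaldehyde | COc1ccc(COc2c(O)cc(C)cc2C=O)cc1
F10 | step 5 | 3-{[(2R)-3,3-dimethyloxiran-2-yl]methoxy}-2-[(4-methoxyphenyl)methoxy]-5-methylbenzaldehyde | CC1(C)O[C@@H]1COc1cc(C)cc(C=O)c1OCc1ccc(OC)cc1
F11 | step 5 | 3-{[(2R)-3,3-dimethyloxiran-2-yl]methoxy}-2-hydroxy-5-methylbenzaldehyde | CC1(C)O[C@@H]1COc1cc(C)cc(C=O)c1O
F12 | step 10 | 18 with its phenol as the triisopropylsilyl ether (benzylic and tertiary hydroxyls free) | CC(C)=C1Cc2ccc(O[Si](C(C)C)(C(C)C)C(C)C)c(CO)c2[C@H]1c1cc(C)cc2c1O[C@H](C(C)(C)O)CO2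
F13 | step 10 | 19 with its phenol as the triisopropylsilyl ether | CC(C)=C1Cc2ccc(O[Si](C(C)C)(C(C)C)C(C)C)c(C=O)c2[C@H]1c1cc(C)cc2c1O[C@H](C(C)(C)O)CO2
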